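## Analysis of the target

The target is a coumestan (6H-benzofuro[3,2-c]chromen-6-one). Its core is numbered here with ring A as C1 to C4a plus C11b, the lactone as O5 and C6, the furan as C6a, C6b, C10a, O11 and C11a, and ring D as C6b to C10a. A 2,2-dimethyldihydropyran is fused across C1–C2 with its oxygen on C1, a methoxy group sits on C3 and a free hydroxyl on C9. There is no stereocentre, so the whole problem is one of regiochemistry and oxidation level. Ring A is a fully differentiated 1,3,5-trioxygenated benzene: its three oxygens are a pyran ether (C1), a methyl ether (C3) and the lactone oxygen (C4a), and C2 and C11b carry carbon substituents. The C11a–C11b bond is flanked by oxygen-bearing carbons on both sides, which makes a late biaryl-type coupling at this bond unattractive. The lactone opens in hydroxide, the electron-rich ring A and its benzylic pyran CH2 are exposed to oxidants and electrophiles, and the C9 phenol has to be masked until the end. Ring D is a resorcinol: O11 on C10a and the hydroxyl on C9 are meta, and C6b, which bonds to C6a, is para to the hydroxyl. These three carbons map onto the carbonyl (C10a), the enol ether carbon (C9) and the α'-carbon (C6b) of a 3-alkoxycyclohex-2-enone. Ring D can therefore be carried as a non-aromatic ring, and the furan closed by cyclodehydration of a 1,4-diketone whose other carbonyl is the ring A aryl ketone C11a.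

## Retrosynthetic reasoning

**Lactone (16 to 15 to 14).** The O5–C6 bond is cut first. It is an aryl ester between a ring A phenol and a carboxyl group that a 2-arylbenzofuran-3-carboxylate holds next to each other, so the forward reaction is an acyl transfer that should need little more than the free phenol. Both phenols of 15 are masked as benzyl ethers in 14, so that one hydrogenolysis frees them together; the C9 hydroxyl is too far from the ester to compete. The pentacycle is thereby reduced to a trisubstituted benzofuran.

**Aromaticity of ring D (14 to 13).** Two hydrogens are added back at C7 and C8. The forward step is a dehydrogenation driven by formation of a benzene ring. In 13 the positions of ring D are distinguished by hybridization and not by the directing effects of an arene, which opens ring D to carbonyl chemistry.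

**Furan (13 to 11 through 12).** The O11–C10a bond is cut, which unfolds the furan into the 1,4-diketone 11, made of the aryl ketone C11a and the ring carbonyl C10a. This cut is chosen because both carbonyl groups exist in a stable, isolable form and the oxygen on C9 is already in place as a benzyl enol ether. The forward step has to close the five-membered ring only and keep the enol ether intact.

**Union of the halves (11 to 6 and 10).** The C6a–C6b bond joins the most acidic carbon of the β-keto ester 6 to the α-carbon of a ketone, so the natural polarity is enolate plus α-bromo ketone 10. The cut is convergent: each half carries one aromatic ring or its precursor. The hindered C11a–C11b bond is not touched; it comes from the starting material.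

**Ring A half (6 to 5 to 4).** The C6–C6a bond is cut as a one-carbon acylation of the methyl ketone 5, which brings in C6 at the carboxyl oxidation level that the lactone needs. The hydroxyl of 4 is benzylated first, because a free ortho-hydroxyl would itself be acylated and cyclized under the carboxylation conditions.

**Chroman (4 to 1 and 2 through 3).** The bond from ring A to the pyran CH2 and the O–CMe2 bond are cut together. Acetophenone 1 is symmetrical: its two open ring positions are equivalent and so are its two hydroxyls. Prenylation by 2 followed by ring closure of 3 can therefore give only one mono-chroman. The hydroxyl that remains in 4 is the one that becomes O5, and the methoxy group is present from the start.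

**Ring D half (10 to 9 to 8 to 7).** The C–Br bond of 10 must sit at the α'-carbon. Direct halogenation of 8 would go to the carbon between the two oxygens, so the halogen is introduced through the cross-conjugated silyl dienol ether 9, made from the kinetic enolate of 8. Enol ether 8 comes from the symmetrical dione 7, for which only one mono-enol ether is possible.

## Alternatives that were turned down

**Alternative 1:** The cut is through C11a–C11b and O5–C6, dividing the target into a ring A phenol and a finished benzofuran. In the forward key step 6-benzyloxy-2-bromobenzofuran-3-carboxylic acid A1 and phloroglucinol A2 are heated with CuSO4 in aqueous NaOH (Hurtley-type C-arylation assisted by the neighbouring carboxylate). Acidification then closes the lactone to give the 1,3-dihydroxycoumestan A3.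
- For it: two bonds and one ring form in one operation, the symmetry of A2 removes any question of where the aryl group goes, and ring A needs no protecting group. On convergence and on the number of steps to the tetracycle it is stronger than the chosen route.
- Against it: A3 still lacks the methyl group and the pyran ring. The C3 hydroxyl (the more acidic one, conjugated with the lactone carbonyl) can probably be methylated selectively, but the prenyl group must then go to C2 and not to C4, which is equally activated, and both operations run on a base-sensitive lactone. A1 is also a 2-halofuran that may hydrolyse in hot hydroxide.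
- Comparison: the symmetry that helps the coupling is paid back as regiochemical decisions after it. The chosen route uses the symmetry of 1 once, before any coupling, and carries a fully defined ring A from 4 onward, at the cost of a longer linear sequence.

**Alternative 2:** The cut is through O5–C4a. In the forward key step the acid A4, 6-acetoxy-2-(5-methoxy-2,2-dimethylchroman-8-yl)benzofuran-3-carboxylic acid, is cyclized oxidatively onto the C4a–H bond with Cu(OAc)2 and (PhCO2)2 or with Pd(OAc)2 and PhI(OAc)2. This gives A5, the 9-O-acetate of 16, and deacetylation finishes the synthesis.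
- For it: ring A needs neither an oxygen at C4a nor a protecting group there, so the aryl fragment is simpler and has one ortho substituent less. Only one ortho C–H is available, because the other ortho carbon carries the pyran oxygen. On simplicity of the ring A fragment it is stronger than the chosen route.
- Against it: the step is an oxidation on the most electron-rich ring of the molecule, next to a benzylic CH2 and a second free ring position, with peroxide or a high-valent iodine reagent. A4 also still requires a 2-arylbenzofuran-3-carboxylate, so the furan problem is not solved by this cut and the step count is not lower. The greatest risk falls on the last carbon–heteroatom bond, when the material is most valuable.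
- Comparison: the chosen route takes O5 from 1, where it costs nothing, and closes the lactone by a redox-neutral acyl transfer. Its risk lies in the middle of the route, in step 8.

**Alternative 3:** The cut is through C6a–C6b and O11–C11a at the pterocarpan oxidation level. In the forward key step the pyrano-fused 2H-chromene A6 and 5-benzyloxy-2-iodophenol A7 react with Pd(OAc)2 and Ag2CO3. The arylpalladium species adds across the chromene olefin (C6a–C6b), and the phenol oxygen captures the benzylic palladium (O11–C11a), giving the cis-fused pterocarpan A8. Oxidation to the coumestan and debenzylation follow.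
- For it: the coupling is convergent, the iodide fixes the ring D regiochemistry, and both skeletal bonds of the five-membered ring form in one step. On convergence and on the directness of the key coupling it is stronger than the chosen route.
- Against it: A8 lies well below the target in oxidation level. The C6 methylene must become a carbonyl and the C6a–C11a bond must be dehydrogenated, while the pyran CH2 on ring A and the benzyl ether CH2 must survive the same oxidants. Two stereocentres are made only to be destroyed, and A6 itself needs several steps from a trioxygenated benzene.
- Comparison: the chosen route has C6 at the carboxyl level from step 3 and needs one dehydrogenation only, which aromatization drives and one equivalent of a mild quinone should accomplish.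

Key step: step 8

Remark: 16 is achiral; 10, 11 and 12 carry stereocentres that are erased in step 8 and are used as racemates or diastereomer mixtures.

## Route

Step 1
Reactants: 1 2',6'-dihydroxy-4'-methoxyacetophenone; 2 2-methylbut-3-en-2-ol
Product: 4 1-(7-hydroxy-5-methoxy-2,2-dimethylchroman-8-yl)ethanone, via C-prenylated acetophenone 3 (not isolated)
Conditions: 2 (0.9 equiv), BF3·OEt2, 1,4-dioxane, rt, then 50 °C
Reagents that add atoms: none
Why: Friedel–Crafts C-prenylation followed by acid-catalysed Markovnikov hydroalkoxylation: the dimethylallyl cation from 2 attacks one of the two equivalent ring carbons between OH and OMe of 1 to give 3, and the only hydroxyl next to the prenyl group adds to the olefin to close the 2,2-dimethylchroman. The symmetry of 1 allows a single mono-chroman, and the remaining hydroxyl stays hydrogen-bonded to the acetyl group.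

Step 2
Reactants: 4 1-(7-hydroxy-5-methoxy-2,2-dimethylchroman-8-yl)ethanone
Product: 5 1-(7-benzyloxy-5-methoxy-2,2-dimethylchroman-8-yl)ethanone
Conditions: BnBr, K2CO3, DMF, 60 °C
Reagents that add atoms: benzyl bromide, BrCc1ccccc1
Why: Williamson etherification of the only acidic O–H; the chelated phenol needs warm DMF. The benzyl ether keeps this oxygen out of the carboxylation in step 3 and comes off under neutral conditions at the end.

Step 3
Reactants: 5 1-(7-benzyloxy-5-methoxy-2,2-dimethylchroman-8-yl)ethanone
Product: 6 methyl 3-(7-benzyloxy-5-methoxy-2,2-dimethylchroman-8-yl)-3-oxopropanoate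
Conditions: NaH (2.5 equiv), (MeO)2CO (excess), toluene, reflux; aq. HCl work-up
Reagents that add atoms: dimethyl carbonate, COC(=O)OC
Why: Crossed Claisen condensation of the methyl ketone enolate with a non-enolizable carbonate; deprotonation of the β-keto ester product drives it forward, and the two ortho substituents do not shield the methyl group.

Step 4
Reactants: 7 cyclohexane-1,3-dione
Product: 8 3-benzyloxycyclohex-2-en-1-one
Conditions: BnOH, TsOH (cat.), toluene, Dean–Stark, reflux
Reagents that add atoms: benzyl alcohol, OCc1ccccc1
Why: Acid-catalysed enol etherification (vinylogous esterification) with azeotropic removal of water; the symmetry of 7 allows one enol ether only.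

Step 5
Reactants: 8 3-benzyloxycyclohex-2-en-1-one
Product: 9 1-benzyloxy-3-(trimethylsilyloxy)cyclohexa-1,3-diene
Conditions: LiN(iPr)2, THF, −78 °C; Me3SiCl, −78 °C to rt; non-aqueous work-up
Reagents that add atoms: chlorotrimethylsilane, C[Si](C)(C)Cl
Why: Kinetic deprotonation of a 3-alkoxycyclohexenone occurs at the α'-carbon (Stork–Danheiser enolate), and O-silylation traps it as the cross-conjugated dienol ether. This fixes the carbon that becomes C6b.

Step 6
Reactants: 9 1-benzyloxy-3-(trimethylsilyloxy)cyclohexa-1,3-diene
Product: 10 6-bromo-3-benzyloxycyclohex-2-en-1-one (racemic)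
Conditions: NBS (1.0 equiv), THF, −78 to 0 °C
Reagents that add atoms: N-bromosuccinimide, O=C1CCC(=O)N1Br
Why: Electrophilic bromination of a silyl enol ether; 9 reacts at the terminus of the silyloxy olefin because the cation formed there is stabilized by both oxygens. Bromine therefore goes to the α'-carbon and not to C2, where direct halogenation of 8 would put it.

Step 7
Reactants: 6 methyl 3-(7-benzyloxy-5-methoxy-2,2-dimethylchroman-8-yl)-3-oxopropanoate; 10 6-bromo-3-benzyloxycyclohex-2-en-1-one
Product: 11 methyl 2-(4-benzyloxy-2-oxocyclohex-3-en-1-yl)-3-(7-benzyloxy-5-methoxy-2,2-dimethylchroman-8-yl)-3-oxopropanoate (mixture of diastereomers)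
Conditions: NaH (1.0 equiv), THF, 0 °C; then 10, THF–DMF, 0 °C to rt
Reagents that add atoms: none
Why: C-alkylation of a stabilized β-keto ester enolate by an α-bromo ketone (SN2, accelerated by the adjacent carbonyl); the soft, weakly basic enolate favours substitution over elimination, and the C6a–C6b bond forms at the only halogenated carbon of 10. The two new stereocentres are not controlled and need not be, since both become sp2 carbons in step 8.

Step 8
Reactants: 11 methyl 2-(4-benzyloxy-2-oxocyclohex-3-en-1-yl)-3-(7-benzyloxy-5-methoxy-2,2-dimethylchroman-8-yl)-3-oxopropanoate
Product: 13 methyl 6-benzyloxy-2-(7-benzyloxy-5-methoxy-2,2-dimethylchroman-8-yl)-4,5-dihydrobenzofuran-3-carboxylate, via cyclic hemiketal 12 (not isolated)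
Conditions: TsOH (anhydrous, 0.1 equiv), benzene, reflux, Dean–Stark trap charged with 4 Å molecular sieves; Et3N quench
Reagents that add atoms: none
Why: Paal–Knorr furan synthesis, the acid cyclodehydration of a 1,4-diketone, here the aryl ketone C11a and the ring carbonyl C10a. The β-keto ester of 11 enolizes toward C6a, and the enol oxygen on C11a adds to the protonated vinylogous ester carbonyl C10a in a 5-exo-trig closure that forms the O11–C10a bond and gives the cis-fused hemiketal 12. The hemiketal hydroxyl ionizes easily, because the cation is stabilized by O11 and, through C10=C9, by the benzyloxy group; loss of the C6b proton then gives the furan 13. No stereocentre survives, as those of 11 and 12 all become sp2 carbons. The step needs closure at C10a only and survival of the benzyl enol ether. The methyl ester is also 1,4 to C10a, but a closure through it (enol lactone or alkoxyfuran) would use a much poorer electrophile and oxygen nucleophile than the ketone pair and should not compete; closure at C9 would need a bridged seven-membered ring. The reaction releases one equivalent of water, which the sieves remove continuously, so the enol ether is not hydrolysed and the C9 oxygen stays fixed as a benzyl ether in a diene conjugated with the furan.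

Step 9
Reactants: 13 methyl 6-benzyloxy-2-(7-benzyloxy-5-methoxy-2,2-dimethylchroman-8-yl)-4,5-dihydrobenzofuran-3-carboxylate
Product: 14 methyl 6-benzyloxy-2-(7-benzyloxy-5-methoxy-2,2-dimethylchroman-8-yl)benzofuran-3-carboxylate
Conditions: DDQ (1.05 equiv), benzene, rt
Reagents that add atoms: none
Why: Quinone dehydrogenation; hydride abstraction from C4 of the dihydrobenzofuran gives a cation delocalized over the furan and the benzyl enol ether, and loss of the C5 proton completes the benzene ring. With one equivalent of DDQ at room temperature, aromatization should be far faster than oxidation at the chroman CH2 or at the benzyl ethers.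

Step 10
Reactants: 14 methyl 6-benzyloxy-2-(7-benzyloxy-5-methoxy-2,2-dimethylchroman-8-yl)benzofuran-3-carboxylate
Product: 16 target coumestan CNP0304440.0, via dihydroxy ester 15 (not isolated)
Conditions: H2 (1 atm), Pd/C (10%), EtOAc–MeOH, rt; filter; TsOH (cat.), toluene, 80 °C
Reagents that add atoms: none
Why: Hydrogenolysis of both benzyl ethers on Pd/C gives 15, in which the ring A phenol lies next to the ester. Lactonization by intramolecular transesterification then closes the six-membered O5–C6 ring with loss of methanol; the C9 phenol is too remote to compete.

## Compound list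

1 | 2',6'-dihydroxy-4'-methoxyacetophenone | CC(=O)c1c(O)cc(OC)cc1O | starting material
2 | 2-methylbut-3-en-2-ol | CC(C)(O)C=C | starting material
3 | 1-[2,6-dihydroxy-4-methoxy-3-(3-methylbut-2-en-1-yl)phenyl]ethanone | CC(=O)c1c(O)cc(OC)c(CC=C(C)C)c1O | intermediate (not isolated)
4 | 1-(7-hydroxy-5-methoxy-2,2-dimethylchroman-8-yl)ethanone | CC(=O)c1c(O)cc(OC)c2CCC(C)(C)Oc12 | intermediate
5 | 1-(7-benzyloxy-5-methoxy-2,2-dimethylchroman-8-yl)ethanone | CC(=O)c1c(OCc2ccccc2)cc(OC)c2CCC(C)(C)Oc12 | intermediate
6 | methyl 3-(7-benzyloxy-5-methoxy-2,2-dimethylchroman-8-yl)-3-oxopropanoate | COC(=O)CC(=O)c1c(OCc2ccccc2)cc(OC)c2CCC(C)(C)Oc12 | intermediate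
7 | cyclohexane-1,3-dione | O=C1CCCC(=O)C1 | starting material
8 | 3-benzyloxycyclohex-2-en-1-one | O=C1CCCC(OCc2ccccc2)=C1 | intermediate
9 | 1-benzyloxy-3-(trimethylsilyloxy)cyclohexa-1,3-diene | C[Si](C)(C)OC1=CCCC(OCc2ccccc2)=C1 | intermediate
10 | 6-bromo-3-benzyloxycyclohex-2-en-1-one (racemic) | O=C1C=C(OCc2ccccc2)CCC1Br | intermediate
11 | methyl 2-(4-benzyloxy-2-oxocyclohex-3-en-1-yl)-3-(7-benzyloxy-5-methoxy-2,2-dimethylchroman-8-yl)-3-oxopropanoate (mixture of diastereomers) | COC(=O)C(C1CCC(OCc2ccccc2)=CC1=O)C(=O)c1c(OCc2ccccc2)cc(OC)c2CCC(C)(C)Oc12 | intermediate
12 | methyl 6-benzyloxy-2-(7-benzyloxy-5-methoxy-2,2-dimethylchroman-8-yl)-7a-hydroxy-3a,4,5,7a-tetrahydrobenzofuran-3-carboxylate (cis-fused, racemic, one enantiomer drawn) | COC(=O)C1=C(c2c(OCc3ccccc3)cc(OC)c3CCC(C)(C)Oc23)O[C@]2(O)C=C(OCc3ccccc3)CC[C@H]12 | intermediate (not isolated)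
13 | methyl 6-benzyloxy-2-(7-benzyloxy-5-methoxy-2,2-dimethylchroman-8-yl)-4,5-dihydrobenzofuran-3-carboxylate | COC(=O)c1c(-c2c(OCc3ccccc3)cc(OC)c3CCC(C)(C)Oc23)oc2C=C(OCc3ccccc3)CCc12 | intermediate
14 | methyl 6-benzyloxy-2-(7-benzyloxy-5-methoxy-2,2-dimethylchroman-8-yl)benzofuran-3-carboxylate | COC(=O)c1c(-c2c(OCc3ccccc3)cc(OC)c3CCC(C)(C)Oc23)oc2cc(OCc3ccccc3)ccc12 | intermediate
15 | methyl 6-hydroxy-2-(7-hydroxy-5-methoxy-2,2-dimethylchroman-8-yl)benzofuran-3-carboxylate | COC(=O)c1c(-c2c(O)cc(OC)c3CCC(C)(C)Oc23)oc2cc(O)ccc12 | intermediate (not isolated)
16 | CNP0304440.0: 9-hydroxy-3-methoxycoumestan with a 2,2-dimethyl-3,4-dihydro-2H-pyran ring fused at C1–C2 (oxygen on C1) | COc1cc2oc(=O)c3c4ccc(O)cc4oc3c2c2c1CCC(C)(C)O2 | target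

## Step count and least certain steps

Total steps: 10. Longest linear sequence: 7 (steps 1, 2, 3, 7, 8, 9, 10; the ring D branch through steps 4, 5, 6 is equally long).

**Step 8 (key step).** The most likely failure is hydrolysis of the vinylogous benzyl ester by the water that the reaction itself releases, before or after ring closure. The closure may also stall because the vinylogous ester carbonyl is a weak electrophile, so that benzyl transfer or cleavage of the β-keto ester take over on long heating. The fallback sets out from 6 and 9 and returns at 13.
- Diazo transfer to 6 (4-acetamidobenzenesulfonyl azide, Et3N, MeCN) gives methyl 3-(7-benzyloxy-5-methoxy-2,2-dimethylchroman-8-yl)-2-diazo-3-oxopropanoate F1.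
- Rh2(OAc)4 (catalytic, CH2Cl2, rt) converts F1 into an electrophilic carbenoid, which the silyloxy diene 9 attacks through its terminal carbon. The ketone oxygen then closes on the silyloxy-stabilized cation, a formal [3+2] cycloaddition of a diazo dicarbonyl compound with an enol ether. This gives methyl 6-benzyloxy-2-(7-benzyloxy-5-methoxy-2,2-dimethylchroman-8-yl)-7a-(trimethylsilyloxy)-3a,4,5,7a-tetrahydrobenzofuran-3-carboxylate F2 (cis-fused, racemic).
- A trace of pyridinium tosylate eliminates the silanol from F2 and gives 13.
- Both furan bonds are made at the ketal oxidation level, so no carbonyl has to be activated and no water is formed.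

**Step 7.** The enolate may remove HBr from 10 (the dienone so formed aromatizes), bromine may be transferred from 10 to the enolate, or O-alkylation may intervene; 10 may also degrade on storage. The fallback sets out from 6 and 9 and returns at 11. It is an oxidative coupling with (NH4)2Ce(NO3)6 (tetravalent cerium, 2 equiv) and NaHCO3 in MeCN at −20 to 0 °C. One-electron oxidation of the enol of 6 gives an electrophilic radical at C6a, which adds to the terminal carbon of 9; a second oxidation and loss of the silyl group give 11 directly. No bromide is needed, and the fallback makes no compound outside the list (F0).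

**Step 1.** A second prenylation at the remaining free ring position, O-alkylation and incomplete ring closure may erode the yield of the mono-chroman. The fallback sets out from 1 and returns at 4.
- Condensation of 1 with 3-methylbut-2-enal in pyridine at 120–140 °C (C-alkylation, dehydration to an ortho-quinone methide and 6π-oxa-electrocyclization) gives 1-(7-hydroxy-5-methoxy-2,2-dimethyl-2H-chromen-8-yl)ethanone F3.
- H2 on Pd/C in EtOAc saturates the chromene olefin and gives 4.
- The aldehyde condensation product is not an alkylating agent, so over-reaction is limited.

**Step 9.** If aromatization is slower than expected or needs excess quinone, hydride abstraction at the benzylic CH2 of the chroman ring or oxidative loss of a benzyl group may compete. The fallback sets out from 13 and returns at 15.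
- Dilute HCl in THF hydrolyses the enol ether to methyl 2-(7-benzyloxy-5-methoxy-2,2-dimethylchroman-8-yl)-6-oxo-4,5,6,7-tetrahydrobenzofuran-3-carboxylate F4.
- Aerobic α,β-dehydrogenation of the ketone with Pd(OCOCF3)2 (catalytic), 2-(dimethylamino)pyridine, TsOH and O2 in DMSO at 80 °C, followed by tautomerization, gives methyl 2-(7-benzyloxy-5-methoxy-2,2-dimethylchroman-8-yl)-6-hydroxybenzofuran-3-carboxylate F5.
- Hydrogenolysis of the one remaining benzyl ether (H2, Pd/C) gives 15, which lactonizes to 16 under the conditions of step 10.

## Further compounds

F1 | step 8 | methyl 3-(7-benzyloxy-5-methoxy-2,2-dimethylchroman-8-yl)-2-diazo-3-oxopropanoate | COC(=O)C(=[N+]=[N-])C(=O)c1c(OCc2ccccc2)cc(OC)c2CCC(C)(C)Oc12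
F2 | step 8 | methyl 6-benzyloxy-2-(7-benzyloxy-5-methoxy-2,2-dimethylchroman-8-yl)-7a-(trimethylsilyloxy)-3a,4,5,7a-tetrahydrobenzofuran-3-carboxylate (cis-fused, racemic, one enantiomer drawn) | COC(=O)C1=C(c2c(OCc3ccccc3)cc(OC)c3CCC(C)(C)Oc23)O[C@]2(O[Si](C)(C)C)C=C(OCc3ccccc3)CC[C@H]12
F0 | step 7 | none | none
F3 | step 1 | 1-(7-hydroxy-5-methoxy-2,2-dimethyl-2H-chromen-8-yl)ethanone | CC(=O)c1c(O)cc(OC)c2C=CC(C)(C)Oc12
F4 | step 9 | methyl 2-(7-benzyloxy-5-methoxy-2,2-dimethylchroman-8-yl)-6-oxo-4,5,6,7-tetrahydrobenzofuran-3-carboxylate | COC(=O)c1c(-c2c(OCc3ccccc3)cc(OC)c3CCC(C)(C)Oc23)oc2CC(=O)CCc12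
F5 | step 9 | methyl 2-(7-benzyloxy-5-methoxy-2,2-dimethylchroman-8-yl)-6-hydroxybenzofuran-3-carboxylate | COC(=O)c1c(-c2c(OCc3ccccc3)cc(OC)c3CCC(C)(C)Oc23)oc2cc(O)ccc12
A1 | alternative 1 | 6-benzyloxy-2-bromobenzofuran-3-carboxylic acid | OC(=O)c1c(Br)oc2cc(OCc3ccccc3)ccc12
A2 | alternative 1 | phloroglucinol | Oc1cc(O)cc(O)c1
A3 | alternative 1 | 9-benzyloxy-1,3-dihydroxy-6H-benzofuro[3,2-c]chromen-6-one | Oc1cc(O)c2c(c1)oc(=O)c1c3ccc(OCc4ccccc4)cc3oc12
A4 | alternative 2 | 6-acetoxy-2-(5-methoxy-2,2-dimethylchroman-8-yl)benzofuran-3-carboxylic acid | COc1ccc(-c2oc3cc(OC(C)=O)ccc3c2C(O)=O)c2OC(C)(C)CCc12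
A5 | alternative 2 | 9-O-acetyl derivative of 16 | COc1cc2oc(=O)c3c4ccc(OC(C)=O)cc4oc3c2c2c1CCC(C)(C)O2
A6 | alternative 3 | 5-methoxy-2,2-dimethyl-3,4-dihydro-2H,8H-pyrano[2,3-f]chromene | COc1cc2OCC=Cc2c2OC(C)(C)CCc12
A7 | alternative 3 | 5-benzyloxy-2-iodophenol | Oc1cc(OCc2ccccc2)ccc1I
A8 | alternative 3 | cis-fused 9-benzyloxy-3-methoxypterocarpan with the 2,2-dimethyldihydropyran fused at C1–C2 (racemic, one enantiomer drawn) | COc1cc2OC[C@H]3c4ccc(OCc5ccccc5)cc4O[C@H]3c2c2OC(C)(C)CCc12
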